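The flask starts with 0.10 M of J and receives 0.0800 M of G over 10 h, which makes 0.800 equivalents of G per J charged.

the same everywhere: J 0.10 M
- south-east: G 0.080 M (fed, over 10 h); the very flask that is asked about, followed so far; the fed solution adds 0.20 times the starting volume
- flask: G 0.0800 M (fed, over 10 h); the fed solution adds 0.20 times the starting volume; time 30 h

south-east run (percent of the J charged)

| time / h | Q / % | J / % |
|---|---|---|
| 2.50 | 9 | 85 |
| 4.00 | 18 | 75 |
| 5.00 | 17 | 65 |
| 8.00 | 27 | 41 |
| 12.0 | 30 | 17 |

(scatter of a reading: 2 percentage points)

- amounts are per litre of the starting volume; all of the dose is in the solution fed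
- the numbers in the tables scatter by 2 percentage points (one standard deviation)

- time, not beyond 30 h, at which the flask holds most Q
- the amount of Q, in percent of the J charged, at that time

From 2.50 h to 8.00 h the readings lose 1.00 J per G fed, so over that stretch the J readings run nearly straight with the feed. The carried quantity is y, the Q held per J lost, a running selectivity. At the first reading it stands at 0.600. Pooling the last two readings gives 0.401, which is lower and carries the scatter of those readings. The Q reading stands lower than the J reading at 8.00 h and higher at 12.0 h, so the two sets of readings cross between those times. Straight lines between those readings cross at 10.1 h, close to the end of the feed. This reckoning takes the end of the feed as the knee. At that time the J line reads 29.0 %, so y gives Q 28.5 %. Taking Q and J as equally ready for G, this reckoning puts the peak at the crossing, with Q declining slowly afterwards.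

The forecast gives 11 h (9.5 h to 14 h) and 30 % (27 % to 33 %), a later time than the crossing: “The peak is flat, and Q falls afterwards.”

The flask peaks at 9.88 h with 29.0 % of Q.

    J + G → Q + X (k = 0.00170 M⁻¹ s⁻¹)
    G + Q → L + X (k = 0.00150 M⁻¹ s⁻¹)
    G + L ⇌ Z + X (K = 0.740, k = 1.30 × 10⁻⁴ M⁻¹ s⁻¹)
    J + X → E (k = 0.00160 M⁻¹ s⁻¹)

At 9.88 h the flask holds 25.6 % of J, so Q per J lost is 0.390, beside the 0.401 read as y from the scattered readings. The neighbour charged with 0.40 M of J keeps 61.8 % of its J at 30.0 h. Applied to its lost J, y gives 15.3 % of Q, and that neighbour holds 16.4 %.

The earlier runs and the new flask were computed for an exercise; scatter was added.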